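**Plan**

- The retrosynthesis first cuts the ester C–O bond at C3 (palmitoleic acid off), then the central C15=C15' double bond, which divides the C40 chain into two C20 retinyl halves that differ only at C3 of ring A.
- The enabling feature: C15 and C15' are both allylic CH2 carbons at the retinol oxidation level (ring A = C1–C6 with oxygen on C3, chain C7–C15, primed locants for the unsubstituted half). Each can be bonded to one sulfur atom as an allylic electrophile, and each then becomes an acidic α-sulfonyl carbon flanked by a tetraene.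
- The oxygenated half is cut further at C11=C12 and C9=C10 (two Horner–Wadsworth–Emmons olefinations) and at C6–C7 (Heck coupling of a ring A enol triflate).
- Forward: actinol → silyl ether → enol triflate → C13 enone → C15 enal → C20 ester → alcohol → bromide. Retinol → bromide → hydroxymethyl sulfone. The halves are joined at sulfur, SO2 is extruded to form C15=C15', then desilylation and acylation follow.
- Stereochemistry: C3 (R) is C4 of (4R,6R)-actinol and is never touched. The E double bonds come from the Heck and olefination steps, from all-trans-retinol and from thermal equilibration after the extrusion. The 9Z bond comes with palmitoleic acid.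

Key step: step 12

Assumption: (4R,6R)-actinol is bought as the single enantiomer (an industrial carotenoid intermediate), and all polyene compounds are handled under argon in dim light.

**Route**

Step 1
Reactants: 1 (4R,6R)-4-hydroxy-2,2,6-trimethylcyclohexanone (actinol)
Product: 2 (4R,6R)-4-(tert-butyldimethylsilyloxy)-2,2,6-trimethylcyclohexanone
Conditions: TBSCl, imidazole, DMF, rt
Reagents that add atoms: tert-butyldimethylsilyl chloride, CC(C)(C)[Si](C)(C)Cl
Why: Imidazole-promoted silyl ether formation on a secondary alcohol leaves the carbinol configuration untouched and gives a protecting group that should survive the basic and organometallic steps ahead.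

Step 2
Reactants: 2 (4R,6R)-4-(tert-butyldimethylsilyloxy)-2,2,6-trimethylcyclohexanone
Product: 4 (4R)-4-(tert-butyldimethylsilyloxy)-2,6,6-trimethylcyclohex-1-en-1-yl trifluoromethanesulfonate, via lithium enolate 3 (not isolated)
Conditions: LiN(i-Pr)2, THF, −78 °C; then PhNTf2, −78 °C to rt
Reagents that add atoms: N-phenylbis(trifluoromethanesulfonimide), O=S(=O)(N(c1ccccc1)S(=O)(=O)C(F)(F)F)C(F)(F)F
Why: The ketone has a single α-hydrogen, so deprotonation gives one enolate, and its O-sulfonylation (enol triflate formation) fixes the C5=C6 double bond of ring A while the C6 stereocentre of 2 is deliberately lost.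

Step 3
Reactants: 4 (4R)-4-(tert-butyldimethylsilyloxy)-2,6,6-trimethylcyclohex-1-en-1-yl trifluoromethanesulfonate; 5 but-3-en-2-one (methyl vinyl ketone)
Product: 6 (3E)-4-[(4R)-4-(tert-butyldimethylsilyloxy)-2,6,6-trimethylcyclohex-1-en-1-yl]but-3-en-2-one
Conditions: PdCl2(PPh3)2 (5 mol %), Et3N, DMF, 75 °C
Reagents that add atoms: none
Why: Heck alkenylation of an enol triflate with an electron-poor alkene (oxidative addition, insertion of the enone, syn β-hydride elimination) should form C6–C7 and deliver the C7=C8 bond as the E-enone.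

Step 4
Reactants: 6 (3E)-4-[(4R)-4-(tert-butyldimethylsilyloxy)-2,6,6-trimethylcyclohex-1-en-1-yl]but-3-en-2-one; 7 diethyl (cyanomethyl)phosphonate
Product: 8 (2E,4E)-5-[(4R)-4-(tert-butyldimethylsilyloxy)-2,6,6-trimethylcyclohex-1-en-1-yl]-3-methylpenta-2,4-dienenitrile
Conditions: NaH, THF, 0 °C to rt
Reagents that add atoms: none
Why: Horner–Wadsworth–Emmons olefination of the methyl ketone with a cyano-stabilised phosphonate anion adds C10–C11 and should favour the 2E nitrile (9E in carotenoid numbering), the minor 2Z isomer being removed by chromatography here or after step 5.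

Step 5
Reactants: 8 (2E,4E)-5-[(4R)-4-(tert-butyldimethylsilyloxy)-2,6,6-trimethylcyclohex-1-en-1-yl]-3-methylpenta-2,4-dienenitrile
Product: 10 (2E,4E)-5-[(4R)-4-(tert-butyldimethylsilyloxy)-2,6,6-trimethylcyclohex-1-en-1-yl]-3-methylpenta-2,4-dienal, via N-aluminated aldimine 9 (not isolated)
Conditions: i-Bu2AlH (1.2 equiv), CH2Cl2, −78 °C; then wet SiO2, 0 °C
Reagents that add atoms: water, O
Why: Partial reduction of a nitrile with i-Bu2AlH stops at the N-aluminated aldimine, which wet silica hydrolyses to the enal under conditions mild enough for the silyl ether and the diene.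

Step 6
Reactants: 10 (2E,4E)-5-[(4R)-4-(tert-butyldimethylsilyloxy)-2,6,6-trimethylcyclohex-1-en-1-yl]-3-methylpenta-2,4-dienal; 11 ethyl (2E)-4-(diethoxyphosphoryl)-3-methylbut-2-enoate
Product: 12 ethyl (3R)-3-(tert-butyldimethylsilyloxy)-all-trans-retinoate
Conditions: n-BuLi, DMPU, THF, −78 to 0 °C
Reagents that add atoms: none
Why: Vinylogous Horner–Wadsworth–Emmons olefination with the γ-phosphonocrotonate anion (one allylic anion from either geometric isomer of the reagent) adds C12–C15 and should give mainly the all-E tetraenoate in THF/DMPU at low temperature.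

Step 7
Reactants: 12 ethyl (3R)-3-(tert-butyldimethylsilyloxy)-all-trans-retinoate
Product: 13 (3R)-3-(tert-butyldimethylsilyloxy)-all-trans-retinol
Conditions: i-Bu2AlH (2.2 equiv), CH2Cl2, −78 °C; aq. potassium sodium tartrate
Reagents that add atoms: none
Why: 1,2-Reduction of a conjugated ester by i-Bu2AlH at low temperature gives the primary allylic alcohol without touching the polyene or the silyl ether.

Step 8
Reactants: 13 (3R)-3-(tert-butyldimethylsilyloxy)-all-trans-retinol
Product: 14 (3R)-3-(tert-butyldimethylsilyloxy)-all-trans-retinyl bromide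
Conditions: PBr3 (0.4 equiv), pyridine (cat.), Et2O, −20 °C, dark; cold aq. NaHCO3 wash, used at once
Reagents that add atoms: phosphorus tribromide, BrP(Br)Br
Why: Bromination of a primary allylic alcohol with PBr3 (phosphite ester, then SN2 at C15) is the standard entry to retinyl halides, and low temperature with a pyridine buffer should spare the silyl ether.

Step 9
Reactants: 15 all-trans-retinol
Product: 16 all-trans-retinyl bromide
Conditions: PBr3 (0.4 equiv), pyridine (cat.), Et2O, −20 °C, dark; cold aq. NaHCO3 wash, used at once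
Reagents that add atoms: phosphorus tribromide, BrP(Br)Br
Why: The same PBr3 bromination turns the primary allylic alcohol of the unsubstituted half into the C15' allylic electrophile.

Step 10
Reactants: 16 all-trans-retinyl bromide; 17 sodium hydroxymethanesulfinate
Product: 18 (all-trans-retinylsulfonyl)methanol (hydroxymethyl retinyl sulfone)
Conditions: HOCH2SO2Na·2H2O (3 equiv), n-Bu4NBr (cat.), DMF, 0 °C to rt, dark
Reagents that add atoms: none
Why: S-Alkylation of hydroxymethanesulfinate by an allylic bromide gives a neutral, extractable hydroxymethyl sulfone (a masked sulfinate), so sulfur reaches the sulfone oxidation level without any oxidant that would attack the pentaene.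

Step 11
Reactants: 18 (all-trans-retinylsulfonyl)methanol; 14 (3R)-3-(tert-butyldimethylsilyloxy)-all-trans-retinyl bromide
Product: 20 (3R)-3-(tert-butyldimethylsilyloxy)retinyl retinyl sulfone, via potassium retinylsulfinate 19 (not isolated)
Conditions: K2CO3, DMF, rt, dark (18 in slight excess)
Reagents that add atoms: none
Why: Mild base triggers loss of formaldehyde from the α-hydroxy sulfone, and the sulfinate set free is S-alkylated by the second allylic bromide (sulfinate alkylation), which joins two different C20 halves at sulfur without a statistical mixture.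

Step 12
Reactants: 20 (3R)-3-(tert-butyldimethylsilyloxy)retinyl retinyl sulfone
Product: 25 (3R)-β-cryptoxanthin tert-butyldimethylsilyl ether, via alpha-bromo sulfone 21 (not isolated), via regioisomeric alpha-bromo sulfone 22 (not isolated), via episulfone 23 (not isolated), via 15Z isomer 24 (not isolated)
Conditions: KOH/Al2O3, CBr2F2, t-BuOH/CH2Cl2, 0 °C to rt, dark; then heptane, 80 °C
Reagents that add atoms: none
Why: KOH on Al2O3 removes a proton from C15 or C15' (each is alpha to the sulfonyl group and allylic to a tetraene), the carbanion takes bromine from CBr2F2 to give 21 or 22, a second deprotonation at the other alpha carbon closes the episulfone 23 by 1,3-displacement of bromide, and cheletropic loss of SO2 from this strained ring leaves the C15=C15' double bond. The closest known reaction type is the Ramberg–Bäcklund reaction with in situ halogenation, which is established for bis-allylic sulfones giving conjugated trienes in carotenoid-type polyenes. No ring of the target is closed; the only ring formed is the transient three-membered thiirane 1,1-dioxide (3-exo-tet closure), and no stereocentre is created. The step needs E geometry at C15=C15': base should epimerise the episulfone toward the trans isomer before extrusion, and any 15Z product 24 should pass to the all-E isomer on brief heating in heptane, because the unhindered central cis bond of a carotenoid isomerises thermally with ease. It also needs the polyene and the C3–O bond to survive: the difluorocarbene left by CBr2F2 adds to alkenes far less readily than dichlorocarbene from CCl4, the solid-supported base keeps exposure short, and C3 carries the base-stable silyl ether in place of the ester. Because the sulfone was built from two different allylic electrophiles, the extrusion can give only the unsymmetrical C40 chain.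

Step 13
Reactants: 25 (3R)-β-cryptoxanthin tert-butyldimethylsilyl ether
Product: 26 (3R)-β-cryptoxanthin
Conditions: n-Bu4NF, THF, 0 °C to rt, dark
Reagents that add atoms: none
Why: Fluoride-induced desilylation breaks only the Si–O bond, so C3 keeps its R configuration and the polyene is not exposed to acid.

Step 14
Reactants: 26 (3R)-β-cryptoxanthin; 27 palmitoleic acid [(9Z)-hexadec-9-enoic acid]
Product: 28 (3R)-β-cryptoxanthin palmitoleate (CNP0382087.1)
Conditions: DCC, DMAP (cat.), CH2Cl2, rt, dark
Reagents that add atoms: none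
Why: Steglich esterification (carbodiimide activation, DMAP acyl transfer) acylates the secondary C3 alcohol on oxygen with retention, and the neutral conditions leave the 9Z bond of the acid and the carotenoid chain unchanged.

**Compound list**

1 | (4R,6R)-4-hydroxy-2,2,6-trimethylcyclohexanone (actinol) | O[C@@H]1C[C@@H](C)C(=O)C(C)(C)C1 | starting material
2 | (4R,6R)-4-(tert-butyldimethylsilyloxy)-2,2,6-trimethylcyclohexanone | CC(C)(C)[Si](C)(C)O[C@@H]1C[C@@H](C)C(=O)C(C)(C)C1 | intermediate
3 | lithium (4R)-4-(tert-butyldimethylsilyloxy)-2,6,6-trimethylcyclohex-1-en-1-olate | [Li+].CC(C)(C)[Si](C)(C)O[C@@H]1CC(C)=C([O-])C(C)(C)C1 | intermediate (not isolated)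
4 | (4R)-4-(tert-butyldimethylsilyloxy)-2,6,6-trimethylcyclohex-1-en-1-yl trifluoromethanesulfonate | CC(C)(C)[Si](C)(C)O[C@@H]1CC(C)=C(OS(=O)(=O)C(F)(F)F)C(C)(C)C1 | intermediate
5 | but-3-en-2-one (methyl vinyl ketone) | C=CC(C)=O | starting material
6 | (3E)-4-[(4R)-4-(tert-butyldimethylsilyloxy)-2,6,6-trimethylcyclohex-1-en-1-yl]but-3-en-2-one [(3R)-3-silyloxy-β-ionone] | CC(C)(C)[Si](C)(C)O[C@@H]1CC(C)=C(/C=C/C(C)=O)C(C)(C)C1 | intermediate
7 | diethyl (cyanomethyl)phosphonate | CCOP(=O)(CC#N)OCC | starting material
8 | (2E,4E)-5-[(4R)-4-(tert-butyldimethylsilyloxy)-2,6,6-trimethylcyclohex-1-en-1-yl]-3-methylpenta-2,4-dienenitrile | CC(C)(C)[Si](C)(C)O[C@@H]1CC(C)=C(/C=C/C(C)=C/C#N)C(C)(C)C1 | intermediate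
9 | N-(diisobutylalumanyl) aldimine of 10 | CC(C)(C)[Si](C)(C)O[C@@H]1CC(C)=C(/C=C/C(C)=C/C=N[Al](CC(C)C)CC(C)C)C(C)(C)C1 | intermediate (not isolated)
10 | (2E,4E)-5-[(4R)-4-(tert-butyldimethylsilyloxy)-2,6,6-trimethylcyclohex-1-en-1-yl]-3-methylpenta-2,4-dienal | CC(C)(C)[Si](C)(C)O[C@@H]1CC(C)=C(/C=C/C(C)=C/C=O)C(C)(C)C1 | intermediate
11 | ethyl (2E)-4-(diethoxyphosphoryl)-3-methylbut-2-enoate (triethyl 3-methyl-4-phosphonocrotonate) | CCOC(=O)/C=C(\C)CP(=O)(OCC)OCC | starting material
12 | ethyl (3R)-3-(tert-butyldimethylsilyloxy)-all-trans-retinoate | CC(C)(C)[Si](C)(C)O[C@@H]1CC(C)=C(/C=C/C(C)=C/C=C/C(C)=C/C(=O)OCC)C(C)(C)C1 | intermediate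
13 | (3R)-3-(tert-butyldimethylsilyloxy)-all-trans-retinol | CC(C)(C)[Si](C)(C)O[C@@H]1CC(C)=C(/C=C/C(C)=C/C=C/C(C)=C/CO)C(C)(C)C1 | intermediate
14 | (3R)-3-(tert-butyldimethylsilyloxy)-all-trans-retinyl bromide | CC(C)(C)[Si](C)(C)O[C@@H]1CC(C)=C(/C=C/C(C)=C/C=C/C(C)=C/CBr)C(C)(C)C1 | intermediate
15 | all-trans-retinol | OC/C=C(C)/C=C/C=C(C)/C=C/C1=C(C)CCCC1(C)C | starting material
16 | all-trans-retinyl bromide | BrC/C=C(C)/C=C/C=C(C)/C=C/C1=C(C)CCCC1(C)C | intermediate
17 | sodium hydroxymethanesulfinate | OCS(=O)[O-].[Na+] | starting material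
18 | (all-trans-retinylsulfonyl)methanol | OCS(=O)(=O)C/C=C(C)/C=C/C=C(C)/C=C/C1=C(C)CCCC1(C)C | intermediate
19 | potassium all-trans-retinylsulfinate | [K+].[O-]S(=O)C/C=C(C)/C=C/C=C(C)/C=C/C1=C(C)CCCC1(C)C | intermediate (not isolated)
20 | (3R)-3-(tert-butyldimethylsilyloxy)retinyl retinyl sulfone | CC(C)(C)[Si](C)(C)O[C@@H]1CC(C)=C(/C=C/C(C)=C/C=C/C(C)=C/CS(=O)(=O)C/C=C(C)/C=C/C=C(C)/C=C/C2=C(C)CCCC2(C)C)C(C)(C)C1 | intermediate
21 | alpha-bromo sulfone, bromine on C15' (configuration at CBr not defined) | CC(C)(C)[Si](C)(C)O[C@@H]1CC(C)=C(/C=C/C(C)=C/C=C/C(C)=C/CS(=O)(=O)C(Br)/C=C(C)/C=C/C=C(C)/C=C/C2=C(C)CCCC2(C)C)C(C)(C)C1 | intermediate (not isolated)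
22 | alpha-bromo sulfone, bromine on C15 (configuration at CBr not defined) | CC(C)(C)[Si](C)(C)O[C@@H]1CC(C)=C(/C=C/C(C)=C/C=C/C(C)=C/C(Br)S(=O)(=O)C/C=C(C)/C=C/C=C(C)/C=C/C2=C(C)CCCC2(C)C)C(C)(C)C1 | intermediate (not isolated)
23 | episulfone: thiirane 1,1-dioxide spanning C15 and C15' (cis/trans not defined) | CC(C)(C)[Si](C)(C)O[C@@H]1CC(C)=C(/C=C/C(C)=C/C=C/C(C)=C/C3C(/C=C(C)/C=C/C=C(C)/C=C/C2=C(C)CCCC2(C)C)S3(=O)=O)C(C)(C)C1 | intermediate (not isolated)
24 | (3R,15Z)-β-cryptoxanthin tert-butyldimethylsilyl ether | CC(C)(C)[Si](C)(C)O[C@@H]1CC(C)=C(/C=C/C(C)=C/C=C/C(C)=C/C=C\C=C(C)\C=C\C=C(C)\C=C\C2=C(C)CCCC2(C)C)C(C)(C)C1 | intermediate (not isolated)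
25 | (3R)-β-cryptoxanthin tert-butyldimethylsilyl ether | CC(C)(C)[Si](C)(C)O[C@@H]1CC(C)=C(/C=C/C(C)=C/C=C/C(C)=C/C=C/C=C(C)/C=C/C=C(C)/C=C/C2=C(C)CCCC2(C)C)C(C)(C)C1 | intermediate
26 | (3R)-β-cryptoxanthin | O[C@@H]1CC(C)=C(/C=C/C(C)=C/C=C/C(C)=C/C=C/C=C(C)/C=C/C=C(C)/C=C/C2=C(C)CCCC2(C)C)C(C)(C)C1 | intermediate
27 | palmitoleic acid [(9Z)-hexadec-9-enoic acid] | CCCCCC/C=C\CCCCCCCC(=O)O | starting material
28 | (3R)-β-cryptoxanthin palmitoleate (CNP0382087.1) | CCCCCC/C=C\CCCCCCCC(=O)O[C@@H]1CC(C)=C(/C=C/C(C)=C/C=C/C(C)=C/C=C/C=C(C)/C=C/C=C(C)/C=C/C2=C(C)CCCC2(C)C)C(C)(C)C1 | target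

**Count and risks**

Total step count: 14. Longest linear sequence: 12 steps (steps 1–8 and 11–14, from actinol 1).

Steps most likely to fail:

Step 12. The delocalised pentaenyl sulfonyl carbanion may be brominated at a vinylogous carbon or more than once, and carbene or base may attack the long polyene, so that extrusion is not clean. The fallback sets out from 14 and 15 and comes back at 25, forming the same C15=C15' bond by a Wittig reaction. Bromide 14 is quaternised with PPh3 (EtOAc, rt) to (3R)-3-(tert-butyldimethylsilyloxy)retinyltriphenylphosphonium bromide F1. Retinol 15 is oxidised with MnO2 (CH2Cl2, rt) to all-trans-retinal F2. The ylide of F1 (NaOCH3, CH3OH/CH2Cl2, 0 °C) is condensed with F2, and the same thermal equilibration in heptane should give 25.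

Step 11. The pentaenyl bromide 14 may ionise and eliminate in DMF before it is attacked at sulfur, and the ambident sulfinate may be alkylated at oxygen or the bromide at a vinylogous carbon. The fallback sets out from 13 and comes back at 20, replacing the bromide by a stable allylic ester. Alcohol 13 is acetylated (Ac2O, pyridine, DMAP, CH2Cl2) to (3R)-3-(tert-butyldimethylsilyloxy)retinyl acetate F3. F3 is then coupled with sulfinate 19, released from 18 by K2CO3, under Pd(PPh3)4 catalysis in THF. This is an allylic substitution through a π-allyl complex of zerovalent palladium; it is reversible for sulfinates and should therefore settle on the conjugated, terminal sulfone 20.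

Step 3. Oxidative addition and alkene insertion may be slow at the tetrasubstituted enol triflate flanked by a methyl and a gem-dimethyl group, so that reduction of the triflate and polymerisation of the enone compete. The fallback sets out from 4 and comes back at 6. Sonogashira coupling of 4 with but-3-yn-2-ol (Pd(PPh3)4, CuI, i-Pr2NH, 40 °C) gives 4-[(4R)-4-(tert-butyldimethylsilyloxy)-2,6,6-trimethylcyclohex-1-en-1-yl]but-3-yn-2-ol F4. Hydroxyl-directed trans-hydroalumination with NaAlH2(OCH2CH2OCH3)2 in THF gives (3E)-4-[(4R)-4-(tert-butyldimethylsilyloxy)-2,6,6-trimethylcyclohex-1-en-1-yl]but-3-en-2-ol F5, and MnO2 oxidation of this allylic alcohol gives 6.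

**Further compounds**

F1 | step 12 | (3R)-3-(tert-butyldimethylsilyloxy)retinyltriphenylphosphonium bromide | [Br-].CC(C)(C)[Si](C)(C)O[C@@H]1CC(C)=C(/C=C/C(C)=C/C=C/C(C)=C/C[P+](c2ccccc2)(c2ccccc2)c2ccccc2)C(C)(C)C1
F2 | step 12 | all-trans-retinal | O=C/C=C(C)/C=C/C=C(C)/C=C/C1=C(C)CCCC1(C)C
F3 | step 11 | (3R)-3-(tert-butyldimethylsilyloxy)-all-trans-retinyl acetate | CC(C)(C)[Si](C)(C)O[C@@H]1CC(C)=C(/C=C/C(C)=C/C=C/C(C)=C/COC(C)=O)C(C)(C)C1
F4 | step 3 | 4-[(4R)-4-(tert-butyldimethylsilyloxy)-2,6,6-trimethylcyclohex-1-en-1-yl]but-3-yn-2-ol (carbinol epimers) | CC(C)(C)[Si](C)(C)O[C@@H]1CC(C)=C(C#CC(C)O)C(C)(C)C1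
F5 | step 3 | (3E)-4-[(4R)-4-(tert-butyldimethylsilyloxy)-2,6,6-trimethylcyclohex-1-en-1-yl]but-3-en-2-ol (carbinol epimers) | CC(C)(C)[Si](C)(C)O[C@@H]1CC(C)=C(/C=C/C(C)O)C(C)(C)C1
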